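## Retrosynthetic overview

1. Target 11 ⇒ oxane tosyl‑hydrin 7 + 4‑iodophenyl acetate 8. The C7–aryl bond is made last by a visible‑light nickel/photoredox cross‑electrophile coupling through iodohydrin 9. It is placed last because by then no alkene remains for the C7 radical to cyclize onto.
2. 7 ⇒ diol tosylate 3 + vanillin acetate 4 by Prins cyclization. This forms the oxane, the only ring built (both aryl rings are bought), making C1–C2 and C1–O and setting C1 and C3 from C5.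
3. 3 ⇒ triol 2 by primary‑selective tosylation; 2 ⇒ 2‑deoxy‑D‑ribose 1 by Wittig methylenation.
4. Stereochemistry: C5 (S) and C6 (R) are C3 and C4 of 2‑deoxy‑D‑ribose. C1 and C3 follow from the chair Prins transition state. No chiral reagent, catalyst or auxiliary is used.

Assumption: C1–C7 number the heptane chain (C1 carries the methoxyphenol ring, C7 is the benzylic CH2 of the 4‑hydroxyphenyl group); 1 is drawn open‑chain although it is sold as the cyclic hemiacetal; 1, 4 and 8 are taken as commercial.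

## Route

Step 1
Reactants: 1 2‑deoxy‑D‑ribose
Product: 2 (2R,3S)‑hex‑5‑ene‑1,2,3‑triol
Conditions: Ph3PCH3Br (3.0 equiv), KOtBu (3.0 equiv), THF, 0 °C → rt, 16 h
Reagents that add atoms: methyltriphenylphosphonium bromide, C[P+](c1ccccc1)(c1ccccc1)c1ccccc1.[Br-]
Why: Wittig methylenation of the open‑chain aldehyde that is in equilibrium with the lactol, with excess ylide absorbing the OH protons; no stereocentre is touched, so C5 (S) and C6 (R) come unchanged from the sugar.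

Step 2
Reactants: 2 (2R,3S)‑hex‑5‑ene‑1,2,3‑triol
Product: 3 (2R,3S)‑2,3‑dihydroxyhex‑5‑en‑1‑yl 4‑methylbenzenesulfonate
Conditions: TsCl (1.05 equiv), Bu2SnO (5 mol %), Et3N (1.1 equiv), CH2Cl2, 0 °C → rt, 3 h
Reagents that add atoms: 4‑toluenesulfonyl chloride, Cc1ccc(cc1)S(=O)(=O)Cl
Why: Tin‑acetal‑catalysed regioselective sulfonylation, in which the five‑membered stannylene of the terminal 1,2‑diol activates the primary oxygen so that only O‑7 is tosylated; no stereocentre is touched.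

Step 3
Reactants: 3 (2R,3S)‑2,3‑dihydroxyhex‑5‑en‑1‑yl 4‑methylbenzenesulfonate; 4 4‑formyl‑2‑methoxyphenyl acetate (vanillin acetate)
Product: 7 4‑[(2R,4R,6S)‑4‑hydroxy‑6‑[(1R)‑1‑hydroxy‑2‑(tosyloxy)ethyl]oxan‑2‑yl]‑2‑methoxyphenyl acetate, via dioxolane acetal 5 (not isolated), via oxan‑4‑yl trifluoroacetate 6 (not isolated)
Conditions: 4 (1.3 equiv), CF3CO2H/CH2Cl2 (1:3), 0 °C → rt, 3 h; concentrate; then NaHCO3 (sat. aq), MeOH, 0 °C, 20 min
Reagents that add atoms: trifluoroacetic acid, OC(=O)C(F)(F)F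
Why: Prins cyclization in which acid opens the reversibly formed acetal 5 to the (E)‑oxocarbenium ion on the homoallylic oxygen, the alkene attacks through a chair with aryl and side chain equatorial (sets C1, 2,6‑cis) and trifluoroacetate caps the oxan‑4‑yl cation equatorially (sets C3, all‑cis), both new centres being dictated by the purchased C5; the acetoxy group keeps the arene electron‑poor enough to suppress oxonia‑Cope scrambling, and brief bicarbonate methanolysis cleaves only the trifluoroacetate.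

Step 4
Reactants: 7 4‑[(2R,4R,6S)‑4‑hydroxy‑6‑[(1R)‑1‑hydroxy‑2‑(tosyloxy)ethyl]oxan‑2‑yl]‑2‑methoxyphenyl acetate; 8 4‑iodophenyl acetate
Product: 11 4‑[(2R,4R,6S)‑4‑hydroxy‑6‑[(1R)‑1‑hydroxy‑2‑(4‑hydroxyphenyl)ethyl]oxan‑2‑yl]‑2‑methoxyphenol, via iodohydrin 9 (not isolated), via coupled diacetate 10 (not isolated)
Conditions: NaI (1.5 equiv), DMA, 50 °C, 6 h, dark; then 8 (1.5 equiv), NiBr2(dme) (10 mol %), 4,4'‑di‑tert‑butyl‑2,2'‑bipyridine (12 mol %), 2,4,5,6‑tetrakis(carbazol‑9‑yl)benzene‑1,3‑dicarbonitrile (4CzIPN, 3 mol %), Et3N (4 equiv), 450 nm LEDs, 35 °C, 24 h; then K2CO3 (3 equiv), MeOH, rt, 1 h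
Reagents that add atoms: none
Why: Proposed new method: a halide‑relay nickel/photoredox cross‑electrophile coupling run in one flask on a β‑hydroxy primary tosylate, in which iodide displaces the tosylate (SN2) to give iodohydrin 9, the excited photocatalyst is reductively quenched by Et3N and returns nickel to its zerovalent state, iodine abstraction by the α‑aminoalkyl radical or by monovalent nickel gives the primary C7 radical (not a stereocentre), this is captured by the aryl–nickel species formed from zerovalent nickel and 8, and reductive elimination from trivalent nickel forms the C7–aryl bond, the base‑free medium keeping both aryl acetates (and so the guaiacyl ring beyond the reach of the excited photocatalyst) until the closing carbonate methanolysis; the closest known reaction type is the nickel/photoredox cross‑electrophile coupling of terminal aliphatic epoxides with aryl iodides through iodohydrins, together with thermal halide‑cocatalysed nickel coupling of alkyl sulfonates.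

## Compound list

1 | 2‑deoxy‑D‑ribose, (3S,4R)‑3,4,5‑trihydroxypentanal, open‑chain form | O=CC[C@H](O)[C@H](O)CO | starting material
2 | (2R,3S)‑hex‑5‑ene‑1,2,3‑triol | C=CC[C@H](O)[C@H](O)CO | intermediate
3 | (2R,3S)‑2,3‑dihydroxyhex‑5‑en‑1‑yl 4‑methylbenzenesulfonate | C=CC[C@H](O)[C@H](O)COS(=O)(=O)c1ccc(C)cc1 | intermediate
4 | 4‑formyl‑2‑methoxyphenyl acetate (vanillin acetate) | CC(=O)Oc1ccc(C=O)cc1OC | starting material
5 | 4‑[(4S,5R)‑4‑(prop‑2‑en‑1‑yl)‑5‑(tosyloxymethyl)‑1,3‑dioxolan‑2‑yl]‑2‑methoxyphenyl acetate, both epimers at the acetal carbon, formed in the flask | C=CC[C@@H]1OC(c2ccc(OC(C)=O)c(OC)c2)O[C@@H]1COS(=O)(=O)c3ccc(C)cc3 | intermediate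
6 | (2R,4R,6S)‑2‑(4‑acetoxy‑3‑methoxyphenyl)‑6‑[(1R)‑1‑hydroxy‑2‑(tosyloxy)ethyl]oxan‑4‑yl trifluoroacetate, formed in the flask | COc1cc([C@H]2C[C@@H](OC(=O)C(F)(F)F)C[C@@H]([C@H](O)COS(=O)(=O)c3ccc(C)cc3)O2)ccc1OC(C)=O | intermediate
7 | 4‑[(2R,4R,6S)‑4‑hydroxy‑6‑[(1R)‑1‑hydroxy‑2‑(tosyloxy)ethyl]oxan‑2‑yl]‑2‑methoxyphenyl acetate | COc1cc([C@H]2C[C@@H](O)C[C@@H]([C@H](O)COS(=O)(=O)c3ccc(C)cc3)O2)ccc1OC(C)=O | intermediate
8 | 4‑iodophenyl acetate | CC(=O)Oc1ccc(I)cc1 | starting material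
9 | 4‑[(2R,4R,6S)‑4‑hydroxy‑6‑[(1S)‑1‑hydroxy‑2‑iodoethyl]oxan‑2‑yl]‑2‑methoxyphenyl acetate, formed in the flask | COc1cc([C@H]2C[C@@H](O)C[C@@H]([C@H](O)CI)O2)ccc1OC(C)=O | intermediate
10 | 4‑[(2R,4R,6S)‑6‑[(1R)‑2‑(4‑acetoxyphenyl)‑1‑hydroxyethyl]‑4‑hydroxyoxan‑2‑yl]‑2‑methoxyphenyl acetate, formed in the flask | COc1cc([C@H]2C[C@@H](O)C[C@@H]([C@H](O)Cc3ccc(OC(C)=O)cc3)O2)ccc1OC(C)=O | intermediate
11 | 4‑[(2R,4R,6S)‑4‑hydroxy‑6‑[(1R)‑1‑hydroxy‑2‑(4‑hydroxyphenyl)ethyl]oxan‑2‑yl]‑2‑methoxyphenol | COc1cc([C@H]2C[C@@H](O)C[C@@H]([C@H](O)Cc3ccc(O)cc3)O2)ccc1O | target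

## Step count and risks

Total steps: 4. Longest linear sequence: 4 (1 → 2 → 3 → 7 → 11).

**Step 4 (proposed new step).** The in‑flask tosylate‑to‑iodide exchange on a β‑oxygenated carbon may be slow, and hydrodehalogenation or aryl homocoupling may compete. The fallback sets out from 7 and comes back at 11 by polar organocopper chemistry. K2CO3 in MeOH closes the tosyl‑hydrin to the terminal epoxide and removes the aryl acetate, giving 4‑[(2R,4R,6S)‑4‑hydroxy‑6‑[(2R)‑oxiran‑2‑yl]oxan‑2‑yl]‑2‑methoxyphenol F1. Copper‑catalysed opening at the terminal carbon with 4‑(tert‑butyldimethylsilyloxy)phenylmagnesium bromide (5 equiv, two consumed by the free OH groups; CuI 20 mol %, THF, −30 → 0 °C) gives 4‑[(2R,4R,6S)‑6‑[(1R)‑2‑[4‑(tert‑butyldimethylsilyloxy)phenyl]‑1‑hydroxyethyl]‑4‑hydroxyoxan‑2‑yl]‑2‑methoxyphenol F2. Bu4NF in THF then gives 11.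

**Step 3.** The free C6 hydroxyl next to the reacting one may hold the aldehyde as the dioxolane, or may capture the oxan‑4‑yl cation through an axial conformer to give a bridged ether. The fallback sets out from 2 and comes back at 7 by masking the terminal diol first and sulfonylating last.
- 2,2‑Dimethoxypropane with pyridinium 4‑toluenesulfonate gives (1S)‑1‑[(4R)‑2,2‑dimethyl‑1,3‑dioxolan‑4‑yl]but‑3‑en‑1‑ol F3, which has only the homoallylic OH free.
- Prins cyclization with 4 (CF3CO2H, CH2Cl2, 0 °C, short time) gives (2R,4R,6S)‑2‑(4‑acetoxy‑3‑methoxyphenyl)‑6‑[(4R)‑2,2‑dimethyl‑1,3‑dioxolan‑4‑yl]oxan‑4‑yl trifluoroacetate F4, not isolated.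
- Bicarbonate methanolysis gives 4‑[(2R,4R,6S)‑6‑[(4R)‑2,2‑dimethyl‑1,3‑dioxolan‑4‑yl]‑4‑hydroxyoxan‑2‑yl]‑2‑methoxyphenyl acetate F5.
- 80 % aqueous AcOH at 40 °C removes the acetonide to give 4‑[(2R,4R,6S)‑6‑[(1R)‑1,2‑dihydroxyethyl]‑4‑hydroxyoxan‑2‑yl]‑2‑methoxyphenyl acetate F6. If the acetonide is already lost in the acid, F6 is obtained directly.
- TsCl with Bu2SnO (5 mol %) and Et3N tosylates the primary OH to give 7.

**Step 2.** Over‑tosylation or tosylation at a secondary OH of the unprotected triol may lower the yield. The fallback sets out from 1 and comes back at 3, fixing the regiochemistry by protection. 2‑Methoxypropene with pyridinium 4‑toluenesulfonate in DMF converts 1 into 3,4‑O‑isopropylidene‑2‑deoxy‑D‑ribopyranose F7. Wittig methylenation (Ph3PCH3Br, KOtBu, THF) gives [(4R,5S)‑2,2‑dimethyl‑5‑(prop‑2‑en‑1‑yl)‑1,3‑dioxolan‑4‑yl]methanol F8, whose only free OH is the primary one. TsCl in pyridine gives [(4R,5S)‑2,2‑dimethyl‑5‑(prop‑2‑en‑1‑yl)‑1,3‑dioxolan‑4‑yl]methyl 4‑methylbenzenesulfonate F9. 80 % aqueous AcOH at 50 °C removes the acetonide to give 3.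

Further compounds
F1 | step 4 | 4‑[(2R,4R,6S)‑4‑hydroxy‑6‑[(2R)‑oxiran‑2‑yl]oxan‑2‑yl]‑2‑methoxyphenol | COc1cc([C@H]2C[C@@H](O)C[C@@H]([C@H]3CO3)O2)ccc1O
F2 | step 4 | 4‑[(2R,4R,6S)‑6‑[(1R)‑2‑[4‑(tert‑butyldimethylsilyloxy)phenyl]‑1‑hydroxyethyl]‑4‑hydroxyoxan‑2‑yl]‑2‑methoxyphenol | COc1cc([C@H]2C[C@@H](O)C[C@@H]([C@H](O)Cc3ccc(O[Si](C)(C)C(C)(C)C)cc3)O2)ccc1O
F3 | step 3 | (1S)‑1‑[(4R)‑2,2‑dimethyl‑1,3‑dioxolan‑4‑yl]but‑3‑en‑1‑ol | C=CC[C@H](O)[C@H]1COC(C)(C)O1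
F4 | step 3 | (2R,4R,6S)‑2‑(4‑acetoxy‑3‑methoxyphenyl)‑6‑[(4R)‑2,2‑dimethyl‑1,3‑dioxolan‑4‑yl]oxan‑4‑yl trifluoroacetate | COc1cc([C@H]2C[C@@H](OC(=O)C(F)(F)F)C[C@@H]([C@H]3COC(C)(C)O3)O2)ccc1OC(C)=O
F5 | step 3 | 4‑[(2R,4R,6S)‑6‑[(4R)‑2,2‑dimethyl‑1,3‑dioxolan‑4‑yl]‑4‑hydroxyoxan‑2‑yl]‑2‑methoxyphenyl acetate | COc1cc([C@H]2C[C@@H](O)C[C@@H]([C@H]3COC(C)(C)O3)O2)ccc1OC(C)=O
F6 | step 3 | 4‑[(2R,4R,6S)‑6‑[(1R)‑1,2‑dihydroxyethyl]‑4‑hydroxyoxan‑2‑yl]‑2‑methoxyphenyl acetate | COc1cc([C@H]2C[C@@H](O)C[C@@H]([C@H](O)CO)O2)ccc1OC(C)=O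
F7 | step 2 | 3,4‑O‑isopropylidene‑2‑deoxy‑D‑ribopyranose (anomer mixture) | OC1C[C@@H]2OC(C)(C)O[C@@H]2CO1
F8 | step 2 | [(4R,5S)‑2,2‑dimethyl‑5‑(prop‑2‑en‑1‑yl)‑1,3‑dioxolan‑4‑yl]methanol | C=CC[C@@H]1OC(C)(C)O[C@@H]1CO
F9 | step 2 | [(4R,5S)‑2,2‑dimethyl‑5‑(prop‑2‑en‑1‑yl)‑1,3‑dioxolan‑4‑yl]methyl 4‑methylbenzenesulfonate | C=CC[C@@H]1OC(C)(C)O[C@@H]1COS(=O)(=O)c2ccc(C)cc2
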